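The route rests on disconnecting the bond between the exocyclic carbinol carbon (Cα, attached to C3 of the oxolane ring O1–C2–C3–C4–C5) and its guaiacyl ring. The key step adds a silyl-protected guaiacyllithium to the all-cis oxolane-3-carbaldehyde 16: in one operation it joins the two halves, forms the aryl–Cα bond and sets the (S)-carbinol centre under Felkin–Anh control. It exploits the C3 ring stereocentre, whose C3–C4 ring bond, flanked by the cis CH2OSi arm on C4, is the large α-substituent. Aldehyde 16 comes from a tandem conjugate addition/alkylation on a menthyloxybutenolide, then a hemiketal reduction that sets the all-cis ring.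

Key step: step 10

Remark: TBSO = tert-butyldimethylsilyloxy; menthyloxy = [(1S,2R,5S)-5-methyl-2-(propan-2-yl)cyclohexyl]oxy, from (+)-menthol; keto diol 10 is drawn in its open form although it equilibrates with hemiketal 11.

Step 1
Reactants: 1 5-hydroxyfuran-2(5H)-one; 2 (+)-menthol
Product: 3 (5S)-5-(menthyloxy)furan-2(5H)-one
Conditions: p-toluenesulfonic acid (cat.), toluene, reflux, Dean–Stark; crystallization from petroleum ether at −20 °C, mother liquor re-equilibrated with acid and recycled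
Reagents that add atoms: none
Why: Acid-catalysed acetalization of the cyclic hemiacylal with the secondary alcohol; the two C5 epimers interconvert under the acid and only the (5S) epimer crystallizes, so the menthyl group fixes C5 by crystallization-induced diastereomer transformation.

Step 2
Reactants: 4 4-(TBSO)-3-methoxybenzaldehyde
Product: 5 2-[4-(TBSO)-3-methoxyphenyl]-1,3-dithiane
Conditions: HS(CH2)3SH, BF3·OEt2 (cat.), CH2Cl2, 0 °C → rt
Reagents that add atoms: propane-1,3-dithiol, SCCCS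
Why: Lewis-acid-catalysed dithioacetalization of the aryl aldehyde gives the Corey–Seebach acyl-anion precursor; no stereocentre is formed.

Step 3
Reactants: 5 2-[4-(TBSO)-3-methoxyphenyl]-1,3-dithiane; 3 (5S)-5-(menthyloxy)furan-2(5H)-one
Product: 8 (3R,4S,5S)-3-[(benzyloxy)methyl]-4-{2-[4-(TBSO)-3-methoxyphenyl]-1,3-dithian-2-yl}-5-(menthyloxy)oxolan-2-one, via lithiated dithiane 6 (not isolated), via lithium enolate 7 (not isolated)
Conditions: n-BuLi, THF, −78 → −20 °C; 3, −78 °C; then BnOCH2Cl, DMPU, −78 → −30 °C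
Reagents that add atoms: benzyl chloromethyl ether, ClCOCc1ccccc1
Why: Feringa-type tandem conjugate addition/enolate alkylation on a 5-alkoxybutenolide: the soft dithianyl anion (Corey–Seebach umpolung) adds 1,4 at C4 anti to the C5 menthyloxy group, and the lithium enolate is then C-alkylated at C3 anti to the bulky C4 substituent, so the acetal centre relays both new stereocentres (3R,4S).

Step 4
Reactants: 8 (3R,4S,5S)-3-[(benzyloxy)methyl]-4-{2-[4-(TBSO)-3-methoxyphenyl]-1,3-dithian-2-yl}-5-(menthyloxy)oxolan-2-one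
Product: 9 (2S,3S)-2-[(benzyloxy)methyl]-3-{2-[4-(TBSO)-3-methoxyphenyl]-1,3-dithian-2-yl}butane-1,4-diol
Conditions: LiAlH4, THF, −10 → 0 °C; H2O, aq. NaOH work-up
Reagents that add atoms: none
Why: Hydride reduction of the lactone acetal (pseudo-ester): reduction of C2 opens the ring, the C5 hemiacetal loses menthoxide and the freed aldehyde is reduced too, so both former carbonyl carbons become CH2OH while the two carbon stereocentres, the dithiane and both ethers are untouched.

Step 5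
Reactants: 9 (2S,3S)-2-[(benzyloxy)methyl]-3-{2-[4-(TBSO)-3-methoxyphenyl]-1,3-dithian-2-yl}butane-1,4-diol
Product: 10 (2S,3S)-3-[(benzyloxy)methyl]-4-hydroxy-2-(hydroxymethyl)-1-[4-(TBSO)-3-methoxyphenyl]butan-1-one
Conditions: MeI, CaCO3, MeCN/H2O (4:1), 40 °C
Reagents that add atoms: water, O
Why: Alkylative dithioacetal hydrolysis: S-methylation turns the dithiane into a leaving group and water unmasks the aryl ketone under CaCO3-buffered, near-neutral conditions that should not epimerize the α-stereocentre or cleave the silyl and benzyl ethers.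

Step 6
Reactants: 10 (2S,3S)-3-[(benzyloxy)methyl]-4-hydroxy-2-(hydroxymethyl)-1-[4-(TBSO)-3-methoxyphenyl]butan-1-one
Product: 13 {(2S,3S,4R)-4-[(benzyloxy)methyl]-2-[4-(TBSO)-3-methoxyphenyl]oxolan-3-yl}methanol, via cyclic hemiketal 11 (not isolated), via oxocarbenium ion 12 (not isolated)
Conditions: Et3SiH, BF3·OEt2, CH2Cl2, −78 → −30 °C
Reagents that add atoms: none
Why: Kishi-type ionic reduction of a hemiketal: the C4 hydroxyl closes onto the ketone (5-exo-trig), BF3·OEt2 ionizes the hemiketal to the aryl-conjugated oxocarbenium ion and Et3SiH delivers hydride to the ring face opposite the two cis CH2O substituents, which sets C2 as (S) and completes the all-cis oxolane.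

Step 7
Reactants: 13 {(2S,3S,4R)-4-[(benzyloxy)methyl]-2-[4-(TBSO)-3-methoxyphenyl]oxolan-3-yl}methanol
Product: 14 (2S,3S,4R)-4-[(benzyloxy)methyl]-2-[4-(TBSO)-3-methoxyphenyl]-3-[(TBSO)methyl]oxolane
Conditions: TBSCl, imidazole, DMF, rt
Reagents that add atoms: tert-butyldimethylsilyl chloride, CC(C)(C)[Si](C)(C)Cl
Why: Standard silylation (Corey protocol) of the only free hydroxyl gives a bulky, poorly coordinating ether next to the future formyl group.

Step 8
Reactants: 14 (2S,3S,4R)-4-[(benzyloxy)methyl]-2-[4-(TBSO)-3-methoxyphenyl]-3-[(TBSO)methyl]oxolane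
Product: 15 {(3R,4S,5S)-5-[4-(TBSO)-3-methoxyphenyl]-4-[(TBSO)methyl]oxolan-3-yl}methanol
Conditions: H2 (1 atm), 10% Pd/C, EtOAc, rt
Reagents that add atoms: none
Why: Catalytic hydrogenolysis cleaves the alkyl benzyl ether; in neutral EtOAc at 1 atm the silyl ethers and the less reactive cyclic benzylic C–O bond are expected to survive.

Step 9
Reactants: 15 {(3R,4S,5S)-5-[4-(TBSO)-3-methoxyphenyl]-4-[(TBSO)methyl]oxolan-3-yl}methanol
Product: 16 (3S,4S,5S)-5-[4-(TBSO)-3-methoxyphenyl]-4-[(TBSO)methyl]oxolane-3-carbaldehyde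
Conditions: 2,2,6,6-tetramethylpiperidin-1-oxyl (cat.), PhI(OAc)2, CH2Cl2, rt; used crude
Reagents that add atoms: none
Why: Oxoammonium (TEMPO) oxidation of the primary alcohol stops at the aldehyde under near-neutral conditions, so the cis α-stereocentre C3 should not epimerize.

Step 10
Reactants: 16 (3S,4S,5S)-5-[4-(TBSO)-3-methoxyphenyl]-4-[(TBSO)methyl]oxolane-3-carbaldehyde; 17 (4-bromo-2-methoxyphenoxy)(tert-butyl)dimethylsilane
Product: 19 (S)-[4-(TBSO)-3-methoxyphenyl]{(3S,4S,5S)-5-[4-(TBSO)-3-methoxyphenyl]-4-[(TBSO)methyl]oxolan-3-yl}methanol, via aryllithium 18 (not isolated)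
Conditions: 17, n-BuLi, THF, −78 °C; then 16, THF, −78 °C; aq. NH4Cl
Reagents that add atoms: none
Why: Bromine–lithium exchange on 17 gives aryllithium 18, whose ipso carbon adds to the formyl carbon of 16 through an open, non-chelated transition state, and aqueous work-up gives the alcohol. The closest known reaction type is the Felkin–Anh-controlled 1,2-addition of an aryllithium to an α-branched aldehyde. No ring is closed. The new carbinol centre is controlled by ring stereocentre C3: the C3–C4 ring bond, whose C4 carries the cis CH2OTBS arm, stands anti to the incoming aryl group, the carbonyl oxygen lies next to the ring methylene C2 and the nucleophile passes the C3–H, which leads to the (S)-configuration. The step needs facial selectivity at the formyl group and no enolization of the α-centre; the bulky, poorly coordinating silyl ether excludes a chelate through the C4 oxygen arm (which would favour the other face), and the low temperature and fast addition keep the cis aldehyde from epimerizing.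

Step 11
Reactants: 19 (S)-[4-(TBSO)-3-methoxyphenyl]{(3S,4S,5S)-5-[4-(TBSO)-3-methoxyphenyl]-4-[(TBSO)methyl]oxolan-3-yl}methanol
Product: 20 (S)-(4-hydroxy-3-methoxyphenyl)[(3S,4S,5S)-5-(4-hydroxy-3-methoxyphenyl)-4-(hydroxymethyl)oxolan-3-yl]methanol
Conditions: Bu4NF, AcOH, THF, 0 °C → rt
Reagents that add atoms: none
Why: Fluoride-mediated cleavage of the two aryl and the one alkyl silyl ether, buffered with acetic acid so that the p-hydroxybenzylic alcohol and ether see neither strong base nor acid (no quinone methide formation), leaves all four stereocentres untouched.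

Compound list
1 | 5-hydroxyfuran-2(5H)-one (racemic) | O=C1OC(O)C=C1 | starting material
2 | (+)-menthol, (1S,2R,5S)-5-methyl-2-(propan-2-yl)cyclohexan-1-ol | O[C@H]1C[C@@H](C)CC[C@@H]1C(C)C | starting material
3 | (5S)-5-(menthyloxy)furan-2(5H)-one | O=C1C=C[C@@H](O[C@H]2C[C@@H](C)CC[C@@H]2C(C)C)O1 | intermediate
4 | 4-(TBSO)-3-methoxybenzaldehyde | COc1cc(C=O)ccc1O[Si](C)(C)C(C)(C)C | starting material
5 | 2-[4-(TBSO)-3-methoxyphenyl]-1,3-dithiane | COc1cc(C2SCCCS2)ccc1O[Si](C)(C)C(C)(C)C | intermediate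
6 | 2-lithio-2-[4-(TBSO)-3-methoxyphenyl]-1,3-dithiane | COc1cc(C2([Li])SCCCS2)ccc1O[Si](C)(C)C(C)(C)C | intermediate
7 | lithium (4S,5S)-4-{2-[4-(TBSO)-3-methoxyphenyl]-1,3-dithian-2-yl}-5-(menthyloxy)-4,5-dihydrofuran-2-olate | [Li]OC1=C[C@H](C2(c3ccc(O[Si](C)(C)C(C)(C)C)c(OC)c3)SCCCS2)[C@@H](O[C@H]4C[C@@H](C)CC[C@@H]4C(C)C)O1 | intermediate
8 | (3R,4S,5S)-3-[(benzyloxy)methyl]-4-{2-[4-(TBSO)-3-methoxyphenyl]-1,3-dithian-2-yl}-5-(menthyloxy)oxolan-2-one | O=C1[C@@H](COCc2ccccc2)[C@H](C3(c4ccc(O[Si](C)(C)C(C)(C)C)c(OC)c4)SCCCS3)[C@@H](O[C@H]5C[C@@H](C)CC[C@@H]5C(C)C)O1 | intermediate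
9 | (2S,3S)-2-[(benzyloxy)methyl]-3-{2-[4-(TBSO)-3-methoxyphenyl]-1,3-dithian-2-yl}butane-1,4-diol | OC[C@@H](COCc1ccccc1)[C@@H](CO)C1(c2ccc(O[Si](C)(C)C(C)(C)C)c(OC)c2)SCCCS1 | intermediate
10 | (2S,3S)-3-[(benzyloxy)methyl]-4-hydroxy-2-(hydroxymethyl)-1-[4-(TBSO)-3-methoxyphenyl]butan-1-one | OC[C@@H](COCc1ccccc1)[C@@H](CO)C(=O)c1ccc(O[Si](C)(C)C(C)(C)C)c(OC)c1 | intermediate
11 | (3S,4R)-4-[(benzyloxy)methyl]-3-(hydroxymethyl)-2-[4-(TBSO)-3-methoxyphenyl]oxolan-2-ol (both C2 anomers) | c1ccccc1COC[C@@H]2COC(O)(c3ccc(O[Si](C)(C)C(C)(C)C)c(OC)c3)[C@@H]2CO | intermediate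
12 | cyclic oxocarbenium ion of 11, (3S,4R)-4-[(benzyloxy)methyl]-3-(hydroxymethyl)-2-[4-(TBSO)-3-methoxyphenyl]oxolan-2-ylium | c1ccccc1COC[C@@H]2C[O+]=C(c3ccc(O[Si](C)(C)C(C)(C)C)c(OC)c3)[C@@H]2CO | intermediate
13 | {(2S,3S,4R)-4-[(benzyloxy)methyl]-2-[4-(TBSO)-3-methoxyphenyl]oxolan-3-yl}methanol | c1ccccc1COC[C@@H]2CO[C@H](c3ccc(O[Si](C)(C)C(C)(C)C)c(OC)c3)[C@@H]2CO | intermediate
14 | (2S,3S,4R)-4-[(benzyloxy)methyl]-2-[4-(TBSO)-3-methoxyphenyl]-3-[(TBSO)methyl]oxolane | c1ccccc1COC[C@@H]2CO[C@H](c3ccc(O[Si](C)(C)C(C)(C)C)c(OC)c3)[C@@H]2CO[Si](C)(C)C(C)(C)C | intermediate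
15 | {(3R,4S,5S)-5-[4-(TBSO)-3-methoxyphenyl]-4-[(TBSO)methyl]oxolan-3-yl}methanol | OC[C@@H]1CO[C@H](c2ccc(O[Si](C)(C)C(C)(C)C)c(OC)c2)[C@@H]1CO[Si](C)(C)C(C)(C)C | intermediate
16 | (3S,4S,5S)-5-[4-(TBSO)-3-methoxyphenyl]-4-[(TBSO)methyl]oxolane-3-carbaldehyde | O=C[C@@H]1CO[C@H](c2ccc(O[Si](C)(C)C(C)(C)C)c(OC)c2)[C@@H]1CO[Si](C)(C)C(C)(C)C | intermediate
17 | (4-bromo-2-methoxyphenoxy)(tert-butyl)dimethylsilane | COc1cc(Br)ccc1O[Si](C)(C)C(C)(C)C | starting material
18 | [4-(TBSO)-3-methoxyphenyl]lithium | COc1cc([Li])ccc1O[Si](C)(C)C(C)(C)C | intermediate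
19 | (S)-[4-(TBSO)-3-methoxyphenyl]{(3S,4S,5S)-5-[4-(TBSO)-3-methoxyphenyl]-4-[(TBSO)methyl]oxolan-3-yl}methanol | COc1cc([C@@H](O)[C@@H]2CO[C@H](c3ccc(O[Si](C)(C)C(C)(C)C)c(OC)c3)[C@@H]2CO[Si](C)(C)C(C)(C)C)ccc1O[Si](C)(C)C(C)(C)C | intermediate
20 | (S)-(4-hydroxy-3-methoxyphenyl)[(3S,4S,5S)-5-(4-hydroxy-3-methoxyphenyl)-4-(hydroxymethyl)oxolan-3-yl]methanol | COc1cc([C@@H](O)[C@@H]2CO[C@H](c3ccc(O)c(OC)c3)[C@@H]2CO)ccc1O | target

Total step count: 11. Longest linear sequence: 10 steps (4 → 5 → 8 → 9 → 10 → 13 → 14 → 15 → 16 → 19 → 20; the branch 1 → 3 → 8 and onward is equally long).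

Steps most likely to fail

Step 10: the aryllithium addition may show poor facial selectivity (attack on the anti-Felkin face), and the basic reagent may epimerize the α-centre of the cis aldehyde. The fallback sets out from 16: 18 is added as before, but the mixture of 19 and its Cα epimer (R)-[4-(TBSO)-3-methoxyphenyl]{(3S,4S,5S)-5-[4-(TBSO)-3-methoxyphenyl]-4-[(TBSO)methyl]oxolan-3-yl}methanol F1 is accepted. The mixture is oxidized with Dess–Martin periodinane in CH2Cl2 to the single aryl ketone [4-(TBSO)-3-methoxyphenyl]{(3S,4S,5S)-5-[4-(TBSO)-3-methoxyphenyl]-4-[(TBSO)methyl]oxolan-3-yl}methanone F2. F2 is then reduced with BH3·SMe2 and (R)-1-methyl-3,3-diphenyltetrahydro-1H,3H-pyrrolo[1,2-c][1,3,2]oxazaborole (the (R)-CBS catalyst) in THF at −20 °C, so that the catalyst (aryl as the large group) and no longer the substrate sets the (S)-carbinol. The route is rejoined at 19.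

Step 6: hydride delivery to the oxocarbenium ion may show poor facial selectivity, and the Lewis acid may cause elimination of the β-hydroxyl or loss of the aryl silyl ether. The fallback sets out from 10: its hemiketal is dehydrated with pyridinium p-toluenesulfonate (toluene, 4 Å molecular sieves, 60 °C) to the cyclic enol ether {(4R)-4-[(benzyloxy)methyl]-2-[4-(TBSO)-3-methoxyphenyl]-4,5-dihydrofuran-3-yl}methanol F3. The tetrasubstituted double bond is then hydrogenated with H2 and [Ir(cod)(PCy3)(py)]PF6 in CH2Cl2. Syn addition of H2 to the face opposite the C4 benzyloxymethyl group, the only stereocentre left, should give the same all-cis oxolane, and the route is rejoined at 13.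

Step 3: the three-component coupling may stall at the alkylation, through proton transfer to the hindered enolate, O-alkylation or slow reaction with the chloromethyl ether. The fallback sets out from 5 and 3: the same conjugate addition is run, but enolate 7 is trapped with gaseous formaldehyde at −78 °C (aldol addition, faster than alkylation) to give (3R,4S,5S)-3-(hydroxymethyl)-4-{2-[4-(TBSO)-3-methoxyphenyl]-1,3-dithian-2-yl}-5-(menthyloxy)oxolan-2-one F4. The primary alcohol is then benzylated without base with 2-benzyloxy-1-methylpyridinium triflate and MgO in PhCF3 at 85 °C, which avoids retro-aldol cleavage and elimination. The route is rejoined at 8.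

Further compounds
F1 | step 10 | (R)-[4-(TBSO)-3-methoxyphenyl]{(3S,4S,5S)-5-[4-(TBSO)-3-methoxyphenyl]-4-[(TBSO)methyl]oxolan-3-yl}methanol | COc1cc([C@H](O)[C@@H]2CO[C@H](c3ccc(O[Si](C)(C)C(C)(C)C)c(OC)c3)[C@@H]2CO[Si](C)(C)C(C)(C)C)ccc1O[Si](C)(C)C(C)(C)C
F2 | step 10 | [4-(TBSO)-3-methoxyphenyl]{(3S,4S,5S)-5-[4-(TBSO)-3-methoxyphenyl]-4-[(TBSO)methyl]oxolan-3-yl}methanone | COc1cc(C(=O)[C@@H]2CO[C@H](c3ccc(O[Si](C)(C)C(C)(C)C)c(OC)c3)[C@@H]2CO[Si](C)(C)C(C)(C)C)ccc1O[Si](C)(C)C(C)(C)C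
F3 | step 6 | {(4R)-4-[(benzyloxy)methyl]-2-[4-(TBSO)-3-methoxyphenyl]-4,5-dihydrofuran-3-yl}methanol | c1ccccc1COC[C@@H]2COC(c3ccc(O[Si](C)(C)C(C)(C)C)c(OC)c3)=C2CO
F4 | step 3 | (3R,4S,5S)-3-(hydroxymethyl)-4-{2-[4-(TBSO)-3-methoxyphenyl]-1,3-dithian-2-yl}-5-(menthyloxy)oxolan-2-one | O=C1[C@@H](CO)[C@H](C3(c4ccc(O[Si](C)(C)C(C)(C)C)c(OC)c4)SCCCS3)[C@@H](O[C@H]5C[C@@H](C)CC[C@@H]5C(C)C)O1
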